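**Retrosynthetic overview**
1. Target 28 ⇐ 27 by ene-type allylic chlorination (C6–Cl, C5=C6 moves to C5=C16).
2. 27 ⇐ aldehyde 25 by the key step: the C9 ketyl radical (SmI2) adds to C8 of the fused β-alkoxybutenolide, forming C8–C9, the oxocane (and so the ten-membered carbocycle) and the centres C8, C9, C17.
3. 25 ⇐ ring-A enol silane 20 + aldehyde 14 by chelation-controlled Mukaiyama aldol (C1–C2), then 1,3-anti reduction (C14), acetylation and hydrazone hydrolysis.
4. 14 ⇐ Sharpless epoxy alcohol 6 + tetronic acid 10 (C4–O by epoxide opening), then ring-closing metathesis (C5=C6); 20 ⇐ 2-methylcyclohexenone via enedione 17, auxiliary-controlled formyl-anion Michael addition (C9–C10) and hydroxymethyl addition (C20–C11).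
5. Ring order: ring A (bought) → butenolide (step 5) → dihydropyran (step 7) → oxocane/ten-membered ring (step 19).

Numbering used for all intermediates (briarane numbering of the target): C1 quaternary ring-A carbon with CH3-15; C2, C3 acetoxy carbons; C4 ether CH; C5 (bears C16); C6 CHCl; C7 lactone CH–O; C8 quaternary ether carbon; C9 CHOH; C10 ring-fusion CH; C11 C(OH)(C20H2OAc); C12, C13 CH2; C14 CHOAc; C17 (bears CH3-18); C19 lactone C=O. β = the face of ring A that carries CH3-15.
Assumption: methyl (2S)-2-hydroxybut-3-enoate is bought as the single enantiomer (otherwise it is obtained by lipase resolution of the commercial racemate).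
For step 12, the auxiliary enantiomer that gives the C10 configuration drawn is chosen by trial.

**Route**

Step 1
Reactants: 1 2-methylbut-1-en-3-yne; 2 formaldehyde (as paraformaldehyde)
Product: 4 4-methylpent-4-en-2-yn-1-ol, via lithium acetylide 3 (not isolated)
Conditions: n-BuLi, THF, −78 °C; (CH2O)n, −78 °C to rt; H2O
Reagents that add atoms: none
Why: Deprotonation of the terminal alkyne and addition of the lithium acetylide to formaldehyde (alkyne hydroxymethylation) gives the propargylic alcohol, with no stereocentre formed.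

Step 2
Reactants: 4 4-methylpent-4-en-2-yn-1-ol
Product: 5 (2E)-4-methylpenta-2,4-dien-1-ol
Conditions: LiAlH4, THF, 0 °C to reflux; H2O
Reagents that add atoms: none
Why: Alkoxide-directed trans-hydroalumination of the propargylic alcohol followed by protonolysis gives only the E allylic alcohol.

Step 3
Reactants: 5 (2E)-4-methylpenta-2,4-dien-1-ol
Product: 6 [(2S,3S)-3-(prop-1-en-2-yl)oxiran-2-yl]methanol
Conditions: Ti(OiPr)4 (10 mol%), L-(+)-diethyl tartrate (12 mol%), t-BuOOH, 4 Å sieves, CH2Cl2, −20 °C
Reagents that add atoms: tert-butyl hydroperoxide, CC(C)(C)OO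
Why: Sharpless asymmetric epoxidation touches only the allylic-alcohol double bond and, with L-(+)-tartrate, gives the (2S,3S) epoxide (as for (E)-hex-2-en-1-ol), which fixes C3 and, after inversion in step 6, C4.

Step 4
Reactants: 7 methyl (2S)-2-hydroxybut-3-enoate; 8 2-bromopropanoyl bromide
Product: 9 methyl (2S)-2-[(2-bromopropanoyl)oxy]but-3-enoate
Conditions: pyridine, CH2Cl2, 0 °C
Reagents that add atoms: none
Why: O-Acylation of the secondary alcohol by the acid bromide leaves the C7 stereocentre untouched, and the CHBr centre is destroyed in the next step.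

Step 5
Reactants: 9 methyl (2S)-2-[(2-bromopropanoyl)oxy]but-3-enoate
Product: 10 (5S)-5-ethenyl-4-hydroxy-3-methylfuran-2(5H)-one
Conditions: SmI2 (2.2 equiv), THF, −78 to 0 °C; 1 M HCl
Reagents that add atoms: none
Why: Proposed new method: two-electron reduction of the α-bromo ester by SmI2 gives a non-basic trivalent-samarium enolate only at the propanoyl carbon, which acylates itself on the neighbouring methyl ester (Dieckmann-type closure) to the tetronic acid without deprotonating the allylic C7–H that an amide base would remove, the closest known chemistry being the SmI2 intramolecular Reformatsky reaction and the base-mediated Dieckmann route to tetronic acids.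

Step 6
Reactants: 6 [(2S,3S)-3-(prop-1-en-2-yl)oxiran-2-yl]methanol; 10 (5S)-5-ethenyl-4-hydroxy-3-methylfuran-2(5H)-one
Product: 11 (5S)-4-{[(3R,4S)-4,5-dihydroxy-2-methylpent-1-en-3-yl]oxy}-5-ethenyl-3-methylfuran-2(5H)-one
Conditions: Ti(OiPr)4 (1.5 equiv), CH2Cl2, rt; aqueous tartaric acid
Reagents that add atoms: none
Why: Proposed new method: the acidic tetronic acid (pKa about 4) serves as the oxygen nucleophile in a Ti(OiPr)4-mediated opening of the 2,3-epoxy alcohol at the distal, allylic carbon with inversion, as carboxylic acids do in the Sharpless regioselective epoxy-alcohol opening, which makes the C4–O–C8 ether and sets C4 anti to C3.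

Step 7
Reactants: 11 tetronate ether diol
Product: 12 (5R,7aS)-5-[(1S)-1,2-dihydroxyethyl]-3,6-dimethyl-5,7a-dihydro-2H-furo[3,2-b]pyran-2-one
Conditions: second-generation Grubbs catalyst RuCl2(=CHPh)(PCy3)(H2IMes) (5 mol%), CH2Cl2, 40 °C
Reagents that add atoms: none
Why: Ring-closing metathesis between the C7 vinyl and C4 isopropenyl groups closes the dihydropyran with loss of ethene and leaves both stereocentres untouched under neutral conditions.

Step 8
Reactants: 12 bicyclic diol
Product: 13 (5R,7aS)-5-[(1S)-1,2-bis(triethylsilyloxy)ethyl]-3,6-dimethyl-5,7a-dihydro-2H-furo[3,2-b]pyran-2-one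
Conditions: TESOTf (2.3 equiv), 2,6-lutidine, CH2Cl2, −78 °C
Reagents that add atoms: triethylsilyl trifluoromethanesulfonate, CC[Si](CC)(CC)OS(=O)(=O)C(F)(F)F
Why: Exhaustive silylation of the diol with a silyl triflate and a hindered pyridine base changes no stereocentre.

Step 9
Reactants: 13 bis(triethylsilyl) ether
Product: 14 (2R)-2-[(5R,7aS)-3,6-dimethyl-2-oxo-5,7a-dihydro-2H-furo[3,2-b]pyran-5-yl]-2-(triethylsilyloxy)acetaldehyde
Conditions: (COCl)2, DMSO, CH2Cl2, −78 to −40 °C; Et3N, −78 °C
Reagents that add atoms: none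
Why: Under Swern conditions a primary triethylsilyl ether is cleaved and oxidised directly to the aldehyde while the secondary one survives, and the low temperature limits β-elimination of the tetronate and epimerisation at C3.

Step 10
Reactants: 2 formaldehyde (as paraformaldehyde)
Product: 15 2-(methoxymethyl)-N-methylidenepyrrolidin-1-amine (formaldehyde RAMP- or SAMP-hydrazone)
Conditions: 1-amino-2-(methoxymethyl)pyrrolidine of the handedness required in step 12, CH2Cl2, rt
Reagents that add atoms: 1-amino-2-(methoxymethyl)pyrrolidine (RAMP or SAMP), COCC1CCCN1N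
Why: Condensation of formaldehyde with the hydrazine auxiliary gives the hydrazone, a neutral chiral formyl-anion equivalent.

Step 11
Reactants: 16 2-methylcyclohex-2-en-1-one
Product: 17 2-methylcyclohex-2-ene-1,4-dione
Conditions: Rh2(cap)4 (1 mol%; cap = caprolactamate), t-BuOOH, K2CO3, CH2Cl2, rt
Reagents that add atoms: tert-butyl hydroperoxide, CC(C)(C)OO
Why: Dirhodium-caprolactamate-catalysed allylic oxidation converts the γ-methylene of the enone into a ketone (enone to enedione oxidation).

Step 12
Reactants: 17 2-methylcyclohex-2-ene-1,4-dione; 15 formaldehyde RAMP- or SAMP-hydrazone (enantiomer giving S at C10)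
Product: 18 (2S)-4-(tert-butyldimethylsilyloxy)-2-[(E)-{[2-(methoxymethyl)pyrrolidin-1-yl]imino}methyl]-3-methylcyclohex-3-en-1-one
Conditions: TBSOTf, CH2Cl2, −78 °C; Et3N; chromatography
Reagents that add atoms: tert-butyldimethylsilyl trifluoromethanesulfonate, CC(C)(C)[Si](C)(C)OS(=O)(=O)C(F)(F)F
Why: Silyl-triflate-promoted Michael addition of the formaldehyde hydrazone (aza-enamine carbon nucleophile) occurs at the unsubstituted enone carbon C10 and leaves the regiodefined tetrasubstituted C14 enol silane, the pyrrolidine auxiliary differentiating the enone faces to set C10 and the minor diastereomer being removed by chromatography.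

Step 13
Reactants: 18 hydrazone ketone enol silane
Product: 20 ring-A enol silane with C11 OTMS and C20 OTMS, via dilithium dialkoxide 19 (not isolated)
Conditions: Bu3SnCH2OH, n-BuLi (2 equiv per stannane), THF, −78 °C; 18; then Me3SiCl, −78 to 0 °C
Reagents that add atoms: (tributylstannyl)methanol, CCCC[Sn](CCCC)(CCCC)CO; chlorotrimethylsilane, C[Si](C)(C)Cl
Why: The hydroxymethyl dianion LiCH2OLi (tin–lithium exchange) adds to the C11 ketone anti to the C10 substituent, which allylic strain with the C1 methyl holds pseudoaxial, so the tertiary oxygen ends cis to C9 and C20 trans, and both alkoxides are capped in the same flask as trimethylsilyl ethers.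

Step 14
Reactants: 20 ring-A enol silane; 14 α-silyloxy aldehyde
Product: 21 C1–C2 aldol adduct (C14 ketone; C2 hydroxyl; C3 OTES)
Conditions: Me2AlCl (3 equiv), CH2Cl2, −78 °C; pH 7 buffer
Reagents that add atoms: none
Why: Mukaiyama aldol addition in which Me2AlCl chelates the aldehyde and α-silyloxy oxygens (Evans chelation with dialkylaluminium chlorides) so that attack gives the 2,3-syn product, while the enol silane reacts through its face anti to the pseudoaxial C10 substituent, creating the C1 quaternary centre with C2 trans to C9.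

Step 15
Reactants: 21 aldol adduct
Product: 22 C2/C14 anti-diol
Conditions: Me4NBH(OAc)3, MeCN/AcOH, −30 °C
Reagents that add atoms: none
Why: Evans–Saksena reduction, in which the C2 hydroxyl binds the triacetoxyborohydride and delivers hydride intramolecularly to the C14 ketone, gives the 1,3-anti diol, that is the axial 14α-hydroxyl cis to C2.

Step 16
Reactants: 22 anti-diol
Product: 23 pentaol hydrazone
Conditions: HF·pyridine, pyridine, THF, 0 °C to rt
Reagents that add atoms: none
Why: Buffered fluoride cleaves the two trimethylsilyl ethers and the triethylsilyl ether in one operation and leaves the hydrazone and the tetronate untouched.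

Step 17
Reactants: 23 pentaol hydrazone
Product: 24 tetraacetate hydrazone
Conditions: Ac2O, pyridine, DMAP (cat.), CH2Cl2, rt
Reagents that add atoms: acetic anhydride, CC(=O)OC(C)=O
Why: Acetylation of the primary and the three secondary hydroxyls (C20, C2, C3, C14) proceeds with DMAP catalysis while the tertiary, axial C11 hydroxyl is not acylated at room temperature.

Step 18
Reactants: 24 tetraacetate hydrazone
Product: 25 tetraacetate C9 aldehyde
Conditions: CuCl2·2H2O, THF/pH 7 phosphate buffer, rt
Reagents that add atoms: water, O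
Why: CuCl2-assisted hydrolysis of the N,N-dialkylhydrazone at neutral pH releases the C9 aldehyde and the auxiliary without touching the acetates, and the equatorial formyl group at C10 is also the thermodynamic epimer.

Step 19
Reactants: 25 tetraacetate C9 aldehyde
Product: 27 cyclised 9-hydroxy lactone with C5=C6 alkene (6-deschloro precursor), via cyclised samarium enolate 26 (not isolated)
Conditions: SmI2 (3 equiv), MeOH (10 equiv), THF (0.005 M), 0 °C
Reagents that add atoms: none
Why: Proposed new method: single-electron reduction of the aldehyde gives the C9 ketyl radical, which adds 8-exo to C8 of the β-alkoxybutenolide (a Nakata-type ketyl/β-alkoxyacrylate cyclisation, known for six- and seven-membered ethers and extended here to the oxocane and a tetrasubstituted acceptor) before a second electron gives the samarium enolate that methanol protonates, C8 being set because the tether on C4 can reach only the face cis to it, C9 by a chelate between the ketyl oxygen and the lactone carbonyl that places O9 anti to the ring oxygen, and C17 by protonation that leaves CH3-18 trans to the new C8–C9 bond, which is also the thermodynamic epimer.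

Step 20
Reactants: 27 6-deschloro precursor
Product: 28 CNP0190959.1
Conditions: Ca(OCl)2, CO2 (solid), CH2Cl2/H2O, 0 °C
Reagents that add atoms: calcium hypochlorite, [Ca+2].[O-]Cl.[O-]Cl
Why: Ene-type allylic chlorination by hypochlorous acid puts chlorine on the less substituted alkene carbon C6 with shift of the double bond to the exocyclic C5=C16 position, and chlorine arrives on the face opposite the five-carbon bridge, giving the 6S chloride cis to the C7 lactone oxygen.

**Compound list**
1 | 2-methylbut-1-en-3-yne | C#CC(C)=C | starting material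
2 | formaldehyde (used as paraformaldehyde) | C=O | starting material
3 | lithium 3-methylbut-3-en-1-yn-1-ide | [Li+].[C-]#CC(C)=C | intermediate
4 | 4-methylpent-4-en-2-yn-1-ol | OCC#CC(C)=C | intermediate
5 | (2E)-4-methylpenta-2,4-dien-1-ol | OC/C=C/C(C)=C | intermediate
6 | [(2S,3S)-3-(prop-1-en-2-yl)oxiran-2-yl]methanol | OC[C@@H]1O[C@H]1C(C)=C | intermediate
7 | methyl (2S)-2-hydroxybut-3-enoate | C=C[C@H](O)C(=O)OC | starting material
8 | 2-bromopropanoyl bromide (racemic) | CC(Br)C(Br)=O | starting material
9 | methyl (2S)-2-[(2-bromopropanoyl)oxy]but-3-enoate (both epimers at CHBr) | C=C[C@H](OC(=O)C(C)Br)C(=O)OC | intermediate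
10 | (5S)-5-ethenyl-4-hydroxy-3-methylfuran-2(5H)-one | OC1=C(C)C(=O)O[C@H]1C=C | intermediate
11 | (5S)-4-{[(3R,4S)-4,5-dihydroxy-2-methylpent-1-en-3-yl]oxy}-5-ethenyl-3-methylfuran-2(5H)-one | OC[C@H](O)[C@H](OC1=C(C)C(=O)O[C@H]1C=C)C(C)=C | intermediate
12 | (5R,7aS)-5-[(1S)-1,2-dihydroxyethyl]-3,6-dimethyl-5,7a-dihydro-2H-furo[3,2-b]pyran-2-one | OC[C@H](O)[C@@H]1OC2=C(C)C(=O)O[C@H]2C=C1C | intermediate
13 | (5R,7aS)-5-[(1S)-1,2-bis(triethylsilyloxy)ethyl]-3,6-dimethyl-5,7a-dihydro-2H-furo[3,2-b]pyran-2-one | CC[Si](CC)(CC)OC[C@H](O[Si](CC)(CC)CC)[C@@H]1OC2=C(C)C(=O)O[C@H]2C=C1C | intermediate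
14 | (2R)-2-[(5R,7aS)-3,6-dimethyl-2-oxo-5,7a-dihydro-2H-furo[3,2-b]pyran-5-yl]-2-(triethylsilyloxy)acetaldehyde | O=C[C@H](O[Si](CC)(CC)CC)[C@@H]1OC2=C(C)C(=O)O[C@H]2C=C1C | intermediate
15 | 2-(methoxymethyl)-N-methylidenepyrrolidin-1-amine (formaldehyde RAMP- or SAMP-hydrazone, one enantiomer; the structures do not show the hand of the auxiliary) | C=NN1CCCC1COC | intermediate
16 | 2-methylcyclohex-2-en-1-one | CC1=CCCCC1=O | starting material
17 | 2-methylcyclohex-2-ene-1,4-dione | CC1=CC(=O)CCC1=O | intermediate
18 | (2S)-4-(tert-butyldimethylsilyloxy)-2-[(E)-{[2-(methoxymethyl)pyrrolidin-1-yl]imino}methyl]-3-methylcyclohex-3-en-1-one | COCC1CCCN1/N=C/[C@H]2C(=O)CCC(O[Si](C)(C)C(C)(C)C)=C2C | intermediate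
19 | dilithium salt of the C11 tertiary and C20 primary alkoxides formed by addition of LiCH2OLi to 18 (O11 cis to C9, C20 trans) | COCC1CCCN1/N=C/[C@H]2[C@]([O-])(C[O-])CCC(O[Si](C)(C)C(C)(C)C)=C2C.[Li+].[Li+] | intermediate
20 | ring-A enol silane: C14(OTBS)=C1(CH3) cyclohexene; C10 bears the RAMP- or SAMP-derived (E)-hydrazonomethyl group (C9, β); C11 bears OSiMe3 (β, cis to C9) and CH2OSiMe3 (C20, α) | COCC1CCCN1/N=C/[C@H]2[C@](O[Si](C)(C)C)(CO[Si](C)(C)C)CCC(O[Si](C)(C)C(C)(C)C)=C2C | intermediate
21 | aldol adduct: C14 ketone; quaternary C1 (CH3-15 β, C2 α and trans to C9); C2–OH and C3–OSiEt3 syn; C4 is C5 of the (5R,7aS)-3,6-dimethyl-5,7a-dihydro-2H-furo[3,2-b]pyran-2-one unit; C9 hydrazone, C11 OSiMe3 and C20 OSiMe3 as in 20 | COCC1CCCN1/N=C/[C@H]2[C@](O[Si](C)(C)C)(CO[Si](C)(C)C)CCC(=O)[C@]2(C)[C@@H](O)[C@H](O[Si](CC)(CC)CC)[C@@H]3OC4=C(C)C(=O)O[C@H]4C=C3C | intermediate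
22 | as 21 with C14 reduced to the axial 14α-alcohol, 1,3-anti to the C2 hydroxyl | COCC1CCCN1/N=C/[C@H]2[C@](O[Si](C)(C)C)(CO[Si](C)(C)C)CC[C@H](O)[C@]2(C)[C@@H](O)[C@H](O[Si](CC)(CC)CC)[C@@H]3OC4=C(C)C(=O)O[C@H]4C=C3C | intermediate
23 | pentaol: free OH at C2, C3, C11, C14 and C20; C9 RAMP- or SAMP-hydrazone; bicyclic butenolide unchanged | COCC1CCCN1/N=C/[C@H]2[C@](O)(CO)CC[C@H](O)[C@]2(C)[C@@H](O)[C@H](O)[C@@H]3OC4=C(C)C(=O)O[C@H]4C=C3C | intermediate
24 | tetraacetate (OAc at C2, C3, C14, C20), free tertiary C11–OH, C9 RAMP- or SAMP-hydrazone | COCC1CCCN1/N=C/[C@H]2[C@](O)(COC(C)=O)CC[C@H](OC(C)=O)[C@]2(C)[C@@H](OC(C)=O)[C@H](OC(C)=O)[C@@H]3OC4=C(C)C(=O)O[C@H]4C=C3C | intermediate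
25 | tetraacetate C9 aldehyde (9,8-seco precursor): ring A with equatorial C10–CHO, C11(OH)(CH2OAc), C14–OAc, C1(CH3)–C2H(OAc)–C3H(OAc)–C4 attached to the fused dihydropyran/butenolide | O=C[C@H]1[C@](O)(COC(C)=O)CC[C@H](OC(C)=O)[C@]1(C)[C@@H](OC(C)=O)[C@H](OC(C)=O)[C@@H]2OC3=C(C)C(=O)O[C@H]3C=C2C | intermediate
26 | cyclised samarium enolate: C8–C9 bond formed, O9–SmI2 alkoxide, C17=C19(OSmI2) lactone enolate | CC=1[C@H]2O[C@]3(C(C)=C(O[Sm](I)I)O[C@H]3C1)[C@@H](O[Sm](I)I)[C@H]1[C@](O)(COC(C)=O)CC[C@H](OC(C)=O)[C@]1(C)[C@@H](OC(C)=O)[C@@H]2OC(C)=O | intermediate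
27 | 6-deschloro precursor: target skeleton with C5(CH3)=C6H in place of C5(=CH2)–C6HCl; all other centres as in the target | CC=1[C@H]2O[C@]3([C@@H](C)C(=O)O[C@H]3C1)[C@@H](O)[C@H]1[C@](O)(COC(C)=O)CC[C@H](OC(C)=O)[C@]1(C)[C@@H](OC(C)=O)[C@@H]2OC(C)=O | intermediate
28 | CNP0190959.1 (2,3,14,20-tetraacetoxy-6-chloro-4,8-epoxy-9,11-dihydroxy briarane lactone with the 5(16)-exocyclic alkene) | C=C1[C@H]2O[C@]3([C@@H](C)C(=O)O[C@H]3[C@H]1Cl)[C@@H](O)[C@H]1[C@](O)(COC(C)=O)CC[C@H](OC(C)=O)[C@]1(C)[C@@H](OC(C)=O)[C@@H]2OC(C)=O | target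

**Step count and risks**
Total steps: 20. Longest linear sequence: 14 steps (steps 1–3, 6–9, 14–20).

The three steps most likely to fail:

Step 19 (radical closure of the oxocane). The acceptor carbon is fully substituted and the ring is eight-membered, so simple reduction or pinacol coupling of the aldehyde may win, and the C9 configuration rests on a chelation model. The fallback sets out from 25 and comes back at 27. It replaces the radical C–C bond formation by a polar umpolung one: an N-heterocyclic-carbene-catalysed intramolecular Stetter reaction (triazolium salt, iPr2NEt, toluene, 60 °C) adds the Breslow intermediate of the aldehyde to C8 and gives the C9 ketone F4. Reduction with Zn(BH4)2, chelated to the ring oxygen, then gives the 9-alcohol 27.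

Step 14 (aldol union). A quaternary centre is formed next to a hindered enol silane, the substrate has many Lewis-basic sites, and the two facial preferences may be mismatched. The fallback sets out from 14 and 20 and comes back at 22. It uses acylation and reduction in place of the aldol. Pinnick oxidation (NaClO2, NaH2PO4, 2-methylbut-2-ene) of 14 gives the α-silyloxy acid F1. 1-Chloro-N,N,2-trimethylprop-1-en-1-amine converts it into the acid chloride F2. ZnCl2-mediated C-acylation of enol silane 20, again anti to the C10 substituent, gives the non-enolisable 1,3-diketone F3. LiBH(s-Bu)3 at −78 °C reduces both ketones: Felkin–Anh attack at C2 next to the non-chelating silyl ether gives the 2,3-syn alcohol, and equatorial attack at C14 gives the axial alcohol, which is 22.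

Step 20 (final chlorination). The alkene is deactivated by two allylic oxygens, proton loss could occur from C4–H instead of the methyl group, and the facial selectivity is only predicted. The fallback sets out from 27 and comes back at 28. It is a two-step allylic transposition: SeO2 (cat.)/t-BuOOH hydroxylates the C5 methyl group to the primary allylic alcohol F5. SOCl2 in Et2O then converts it, through the chlorosulfite and SNi' delivery to the open face of C6, into the rearranged secondary chloride 28.

Further compounds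
F1 | step 14 | (2R)-2-[(5R,7aS)-3,6-dimethyl-2-oxo-5,7a-dihydro-2H-furo[3,2-b]pyran-5-yl]-2-(triethylsilyloxy)acetic acid | OC(=O)[C@H](O[Si](CC)(CC)CC)[C@@H]1OC2=C(C)C(=O)O[C@H]2C=C1C
F2 | step 14 | (2R)-2-[(5R,7aS)-3,6-dimethyl-2-oxo-5,7a-dihydro-2H-furo[3,2-b]pyran-5-yl]-2-(triethylsilyloxy)acetyl chloride | ClC(=O)[C@H](O[Si](CC)(CC)CC)[C@@H]1OC2=C(C)C(=O)O[C@H]2C=C1C
F3 | step 14 | 1,3-diketone: as 21 with a C2 ketone in place of the C2 carbinol | COCC1CCCN1/N=C/[C@H]2[C@](O[Si](C)(C)C)(CO[Si](C)(C)C)CCC(=O)[C@]2(C)C(=O)[C@H](O[Si](CC)(CC)CC)[C@@H]3OC4=C(C)C(=O)O[C@H]4C=C3C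
F4 | step 19 | C9 ketone: as 27 with C9=O in place of C9H–OH | CC=1[C@H]2O[C@]3([C@@H](C)C(=O)O[C@H]3C1)C(=O)[C@H]1[C@](O)(COC(C)=O)CC[C@H](OC(C)=O)[C@]1(C)[C@@H](OC(C)=O)[C@@H]2OC(C)=O
F5 | step 20 | C16 primary allylic alcohol: as 27 with CH2OH on C5 in place of CH3 | OCC=1[C@H]2O[C@]3([C@@H](C)C(=O)O[C@H]3C1)[C@@H](O)[C@H]1[C@](O)(COC(C)=O)CC[C@H](OC(C)=O)[C@]1(C)[C@@H](OC(C)=O)[C@@H]2OC(C)=O
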